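(The readings come from a simulation for substances that don't exist, noise included.)

J was the species I followed in three new flasks, which differed in their charge of L.

| setting | ochre | amber | Saturday's | Monday's | Thursday's |
|---|---|---|---|---|---|
| J | 0.028 M | 0.028 M | 0.028 M | 0.028 M | 0.028 M |
| X | 0.028 M | 0.028 M | 0.0280 M | 0.0280 M | 0.0280 M |
| L | 0.025 M | 0.042 M | 0.0310 M | 0.0520 M | 0.0400 M |
| remark | run made earlier | run made earlier |  |  |  |
| time |  |  | 10 min | 10 min | 10 min |

| run | time / min | E / % | J / % |
|---|---|---|---|
| ochre | 1.33 | 3.8 | 87.6 |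
| ochre | 2.50 | 5.6 | 79.7 |
| ochre | 4.00 | 7.9 | 67.2 |
| ochre | 5.00 | 10.1 | 62.1 |
| amber | 0.667 | 1.1 | 92.9 |
| amber | 2.00 | 4.1 | 82.6 |
| amber | 3.00 | 7.0 | 74.3 |
| amber | 5.00 | 9.4 | 62.0 |

(scatter of a reading: 0.5 percentage points)

- which of the two there is more of at the end, Saturday's (E / Z)
- which of the two there is more of at the end, Monday's (E / Z)
- which of the two there is more of at the end, Thursday's (E / Z)
- final E, as a percentage of the J charged, in Saturday's
- final E, as a percentage of the J charged, in Monday's
- final E, as a percentage of the J charged, in Thursday's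

- a reading or a percentage of E counts all its forms, free or not

In the ochre and amber runs J read 62.1 % and 62.0 % at 5.00 min, although L was 0.025 M in one and 0.042 M in the other. I therefore took the loss of J as first order and free of L, and read a constant of 0.0954 min⁻¹ off the two readings. Over the asked 10 min that makes 0.954 turnovers, the turnover count being the time multiplied by that constant. The fraction of J remaining is exp(−count), so 61.5 % of the J charged had gone by my reckoning.

At 5.00 min E read 10.1 % and 9.4 %, and over the J gone by then the two runs give a share of 0.257, as a reading. I used that one share for all three flasks, which put E at 15.8 %. I put the remaining 45.7 % on Z, so my reckoning had Z ahead of E.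

The forecast, saying “E is a roughly constant quarter of the J consumed”, named Z, Z and Z for Saturday's, Monday's and Thursday's and put E at 15.5 %, 15.5 % and 15.5 %, lower than my figure.

The flasks gave E at 16.2 % in Saturday's, 14.4 % in Monday's and 15.4 % in Thursday's, with Z at 33.4 %, 29.4 % and 31.6 %.

    X + D → E (k = 5.10 M⁻¹ s⁻¹)
    L + D → Q (k = 3.30 M⁻¹ s⁻¹)
    D → Z (k = 0.270 s⁻¹)
    J → D (k = 0.00160 s⁻¹)
    G ⇌ E, rate k5*(cs5 - [E]) while solid is left; crystals form when [E] > cs5 (solubility = 1.90 mM, k = 0.130 s⁻¹)

The clock is J to D, the rate-limiting step, with a half-life of 7.2 min against 2.6 s for D to Z by that step alone. Thursday's was not at rest at 10 min: with 0.954 turnovers behind it, J stood at 38.3 %. At 40 min the count is 3.82, which reckons J at 2.20 %; Thursday's, read at that time, held 2.15 %, with E at 23.7 %. Left ten times as long, 9.54 turnovers, Thursday's reached E 24.2 % and Z 52.4 %, with J at 0.00677 %.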